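The synthesis rests on cutting the aryl ether bond O1–C8a of ring C instead of the usual O1–C2 bond. C8a of ring A lies ortho to the C4 carbonyl, which activates a C8a triflate, and the C2–O1 bond at the stereocentre is never broken. C2 is therefore set first by a catalytic asymmetric Mukaiyama aldol addition. One palladium-catalysed intramolecular etherification then closes ring C with retention and gives the unprotected target directly. Its precursor is an open-chain (S)-β-hydroxy ketone that carries the C8a triflate, the C8 prenyl group and the free, chelated 5-OH. A para-Claisen–Cope shift places prenyl next to triflate.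

Key step: step 6

Assumption: the (4R)-oxazaborolidinone is taken to leave the Si face of 2,4,6-trimethoxybenzaldehyde open, mirroring the Re-face addition that its (4S) antipode directs on simple aromatic aldehydes; the configuration of the aldol is to be confirmed through its MTPA esters before ring closure. Flavanone numbering (O1, C2–C4, C4a, C5–C8, C8a) is used for all intermediates.

Step 1
Reactants: 1 1-(2,6-dihydroxy-4-methoxyphenyl)ethanone; 2 1-bromo-3-methylbut-2-ene (prenyl bromide)
Product: 3 1-[2-hydroxy-4-methoxy-6-(3-methylbut-2-enyloxy)phenyl]ethanone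
Conditions: K2CO3 (1.2 equiv), acetone, reflux
Reagents that add atoms: none
Why: Williamson etherification in which only one of the two equivalent phenols reacts readily, because after the first O-alkylation the remaining OH is locked in a hydrogen bond to the acetyl carbonyl, and K2CO3 in acetone favours O- over C-alkylation.

Step 2
Reactants: 3 1-[2-hydroxy-4-methoxy-6-(3-methylbut-2-enyloxy)phenyl]ethanone
Product: 4 2-acetyl-5-methoxy-3-(3-methylbut-2-enyloxy)phenyl trifluoromethanesulfonate
Conditions: Tf2O (1.2 equiv), pyridine (3 equiv), CH2Cl2, 0 °C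
Reagents that add atoms: triflic anhydride, O=S(=O)(OS(=O)(=O)C(F)(F)F)C(F)(F)F
Why: O-sulfonylation of the chelated phenol by the strongly electrophilic anhydride turns the oxygen on future C8a into a leaving group, while pyridine buffers the acid so that the prenyl ether survives.

Step 3
Reactants: 4 2-acetyl-5-methoxy-3-(3-methylbut-2-enyloxy)phenyl trifluoromethanesulfonate
Product: 7 2-acetyl-3-hydroxy-5-methoxy-6-(3-methylbut-2-enyl)phenyl trifluoromethanesulfonate, via ortho-dienone 5 (not isolated), via para-dienone 6 (not isolated)
Conditions: N,N-diethylaniline, 190 °C, sealed tube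
Reagents that add atoms: none
Why: Tandem aromatic Claisen–Cope (para-Claisen) rearrangement, in which the first [3,3] shift to the only free ortho carbon gives a crowded 1,1-dimethylallyl dienone that passes the chain on by a second [3,3] shift to the para carbon between OTf and OMe before it can enolise, so that the prenyl group and the free phenol appear exactly at future C8 and C5.

Step 4
Reactants: 7 2-acetyl-3-hydroxy-5-methoxy-6-(3-methylbut-2-enyl)phenyl trifluoromethanesulfonate
Product: 8 5-methoxy-6-(3-methylbut-2-enyl)-3-(trimethylsilyloxy)-2-[1-(trimethylsilyloxy)vinyl]phenyl trifluoromethanesulfonate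
Conditions: TMSOTf (2.4 equiv), Et3N (3 equiv), CH2Cl2, 0 °C; pentane, cold aq. NaHCO3 wash; used crude
Reagents that add atoms: trimethylsilyl trifluoromethanesulfonate, C[Si](C)(C)OS(=O)(=O)C(F)(F)F
Why: Soft enolisation (silyl enol ether formation) gives the only possible, terminal enol silane and at the same time masks the phenol as a transient silyl ether, and neither the triflate nor the alkene is touched.

Step 5
Reactants: 8 5-methoxy-6-(3-methylbut-2-enyl)-3-(trimethylsilyloxy)-2-[1-(trimethylsilyloxy)vinyl]phenyl trifluoromethanesulfonate; 9 2,4,6-trimethoxybenzaldehyde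
Product: 11 3-hydroxy-2-[(3S)-3-hydroxy-3-(2,4,6-trimethoxyphenyl)propanoyl]-5-methoxy-6-(3-methylbut-2-enyl)phenyl trifluoromethanesulfonate, via bis-silyl aldol ether 10 (not isolated)
Conditions: (4R)-2-butyl-4-(1H-indol-3-ylmethyl)-3-tosyl-1,3,2-oxazaborolidin-5-one (20 mol %), EtCN, −78 °C; then TBAF/AcOH (1:1, 2.2 equiv), THF, 0 °C; Et3N-deactivated SiO2
Reagents that add atoms: none
Why: Catalytic enantioselective Mukaiyama aldol addition in which the aldehyde binds to boron with its Re face covered by the indole ring, so the enol silane attacks the Si face and sets C2 as (S), and buffered fluoride then frees both hydroxyl groups without acid (ionisation of the electron-rich carbinol) or base (retro-aldol cleavage).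

Step 6
Reactants: 11 3-hydroxy-2-[(3S)-3-hydroxy-3-(2,4,6-trimethoxyphenyl)propanoyl]-5-methoxy-6-(3-methylbut-2-enyl)phenyl trifluoromethanesulfonate
Product: 12 (2S)-5-hydroxy-7-methoxy-8-(3-methylbut-2-enyl)-2-(2,4,6-trimethoxyphenyl)-2,3-dihydrochromen-4-one
Conditions: [(allyl)PdCl]2 (2.5 mol %), RockPhos [2-(di-tert-butylphosphino)-3-methoxy-6-methyl-2',4',6'-triisopropylbiphenyl, 6 mol %], K3PO4 (2.5 equiv), 4 Å MS, degassed toluene, 55 °C; pH 7 phosphate buffer work-up
Reagents that add atoms: none
Why: Zerovalent palladium ligated by RockPhos inserts into the C8a–OTf bond, which the ortho C4 carbonyl makes electron-poor; the C2 hydroxyl then binds the cationic divalent palladium centre, is deprotonated there by phosphate, and C–O reductive elimination forms O1–C8a. The closest known reaction type is the intramolecular Buchwald–Hartwig etherification of aryl halides and sulfonates that carry a tethered secondary alcohol, which converts enantioenriched carbinols into chromans without loss of configuration. Ring C, the only ring closed, forms as a six-membered ring by reductive elimination from a seven-membered oxapalladacycle (Pd, C8a, C4a, C4, C3, C2, O1). No stereocentre is created: C2 keeps its (S) configuration because the C2–O1 bond is never broken and no free alkoxide accumulates that could start a retro-aldol cleavage. The alcohol must win over the 5-OH, over loss of water across C2–C3 and over β-hydride elimination: the 5-OH is chelated to C4=O and sits meta to C8a so it cannot reach the metal, its phenoxide turns the ketone into a vinylogous carboxylate and so lowers the acidity of the C3 hydrogens, and the bulky ligand together with the electron-poor, doubly ortho-substituted aryl group speeds reductive elimination. The C8 prenyl group stays out because its insertion would need a four-membered or a 5-endo ring closure.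

Compound list
1 | 1-(2,6-dihydroxy-4-methoxyphenyl)ethanone | CC(=O)c1c(O)cc(OC)cc1O | starting material
2 | 1-bromo-3-methylbut-2-ene (prenyl bromide) | CC(C)=CCBr | starting material
3 | 1-[2-hydroxy-4-methoxy-6-(3-methylbut-2-enyloxy)phenyl]ethanone | CC(=O)c1c(O)cc(OC)cc1OCC=C(C)C | intermediate
4 | 2-acetyl-5-methoxy-3-(3-methylbut-2-enyloxy)phenyl trifluoromethanesulfonate | CC(=O)c1c(OS(=O)(=O)C(F)(F)F)cc(OC)cc1OCC=C(C)C | intermediate
5 | ortho-dienone, 2-acetyl-5-methoxy-4-(2-methylbut-3-en-2-yl)-3-oxocyclohexa-1,5-dien-1-yl trifluoromethanesulfonate (racemic, not isolated) | CC(=O)C1=C(OS(=O)(=O)C(F)(F)F)C=C(OC)C(C(C)(C)C=C)C1=O | intermediate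
6 | para-dienone, 2-acetyl-5-methoxy-6-(3-methylbut-2-enyl)-3-oxocyclohexa-1,4-dien-1-yl trifluoromethanesulfonate (racemic, not isolated) | CC(=O)C1=C(OS(=O)(=O)C(F)(F)F)C(CC=C(C)C)C(OC)=CC1=O | intermediate
7 | 2-acetyl-3-hydroxy-5-methoxy-6-(3-methylbut-2-enyl)phenyl trifluoromethanesulfonate | CC(=O)c1c(O)cc(OC)c(CC=C(C)C)c1OS(=O)(=O)C(F)(F)F | intermediate
8 | 5-methoxy-6-(3-methylbut-2-enyl)-3-(trimethylsilyloxy)-2-[1-(trimethylsilyloxy)vinyl]phenyl trifluoromethanesulfonate | C=C(O[Si](C)(C)C)c1c(O[Si](C)(C)C)cc(OC)c(CC=C(C)C)c1OS(=O)(=O)C(F)(F)F | intermediate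
9 | 2,4,6-trimethoxybenzaldehyde | COc1cc(OC)c(C=O)c(OC)c1 | starting material
10 | bis-silyl aldol ether, the (S)-configured O,O'-bis(trimethylsilyl) derivative of 11 (not isolated) | COc1cc(OC)c([C@H](CC(=O)c2c(O[Si](C)(C)C)cc(OC)c(CC=C(C)C)c2OS(=O)(=O)C(F)(F)F)O[Si](C)(C)C)c(OC)c1 | intermediate
11 | 3-hydroxy-2-[(3S)-3-hydroxy-3-(2,4,6-trimethoxyphenyl)propanoyl]-5-methoxy-6-(3-methylbut-2-enyl)phenyl trifluoromethanesulfonate | COc1cc(OC)c([C@H](CC(=O)c2c(O)cc(OC)c(CC=C(C)C)c2OS(=O)(=O)C(F)(F)F)O)c(OC)c1 | intermediate
12 | (2S)-5-hydroxy-7-methoxy-8-(3-methylbut-2-enyl)-2-(2,4,6-trimethoxyphenyl)-2,3-dihydrochromen-4-one | COc1cc(OC)c([C@@H]2CC(=O)c3c(O)cc(OC)c(CC=C(C)C)c3O2)c(OC)c1 | target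

Total step count: 6. Longest linear sequence: 6 (1 to 12).

Steps most likely to fail

Step 6.
- **Risk:** The aldol may lose water or undergo retro-aldol cleavage under the base before palladium engages it. The palladium alkoxide may undergo β-hydride elimination. Oxidative addition at the doubly ortho-substituted phenoxide ring may be sluggish. The triflyl group may be transferred to the phenoxide.
- **Fallback:** The prenyl ether is kept on O5 as the protecting group during ring closure, and the sigmatropic shift is moved to the end.
  - Setting out from 4, TMSOTf/Et3N should give the silyl enol ether F1.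
  - The same oxazaborolidinone-catalysed addition to 9, followed by TBAF/AcOH, should give the (S)-aldol F2.
  - Palladium-catalysed etherification of this phenol-free and less crowded triflate should give the (S)-5-prenyloxyflavanone F3.
  - A Claisen–Cope shift catalysed by Eu(fod)3 (CHCl3, 60 °C), a reaction type known for 5-prenyloxyflavanones, comes back to the route at 12.
  - This order has the same length. It is the second choice because heat and a Lewis acid then act on the finished C2 stereocentre.

Step 5.
- **Risk:** Turnover may be poor with the electron-rich, doubly ortho-substituted aldehyde. Facial selectivity may be poor because the donor aldehyde stacks less well on the indole. The product carbinol may ionise on the Lewis acid.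
- **Fallback:** Asymmetric catalysis is replaced by a racemic aldol addition followed by acylative kinetic resolution.
  - Setting out from 7, the phenoxide-enolate dianion (LiHMDS, 2.2 equiv, THF, −78 °C) adds to 9 to give the racemic aldol F4.
  - (R)-Benzotetramisole [(2R)-2-phenyl-2,3-dihydroimidazo[2,1-b][1,3]benzothiazole, 5 mol %] is then used with isobutyric anhydride (0.6 equiv) and i-Pr2NEt in CHCl3 at 0 °C.
  - It is expected to acylate the (R)-carbinol faster, giving the (R)-isobutyrate F5 and leaving the (S)-alcohol. After chromatography this comes back to the route at 11.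

Step 3.
- **Risk:** The rearrangement may stop at the ortho stage through enolisation before the Cope shift. The prenyl group may be lost thermally. The triflate may suffer S–O cleavage at high temperature.
- **Fallback:** The sigmatropic relay is replaced by direct C-alkylation and steric differentiation of the two phenols.
  - Setting out from 1, prenyl bromide 2 in aqueous KOH at 0 °C alkylates one of the two equivalent ring CH positions to give the C-prenyl acetophenone F6.
  - TBSCl/imidazole (DMF, 0 °C) silylates the less hindered phenol, the one flanked by H, to give the mono-silyl ether F7.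
  - Tf2O/pyridine converts the remaining phenol next to the prenyl group into the silyl ether triflate F8.
  - TBAF/AcOH (THF, 0 °C) comes back to the route at 7.

Further compounds
F1 | step 6 | 5-methoxy-3-(3-methylbut-2-enyloxy)-2-[1-(trimethylsilyloxy)vinyl]phenyl trifluoromethanesulfonate | C=C(O[Si](C)(C)C)c1c(OS(=O)(=O)C(F)(F)F)cc(OC)cc1OCC=C(C)C
F2 | step 6 | 2-[(3S)-3-hydroxy-3-(2,4,6-trimethoxyphenyl)propanoyl]-5-methoxy-3-(3-methylbut-2-enyloxy)phenyl trifluoromethanesulfonate | COc1cc(OC)c([C@H](CC(=O)c2c(OCC=C(C)C)cc(OC)cc2OS(=O)(=O)C(F)(F)F)O)c(OC)c1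
F3 | step 6 | (2S)-7-methoxy-5-(3-methylbut-2-enyloxy)-2-(2,4,6-trimethoxyphenyl)-2,3-dihydrochromen-4-one | COc1cc(OC)c([C@@H]2CC(=O)c3c(OCC=C(C)C)cc(OC)cc3O2)c(OC)c1
F4 | step 5 | racemic 3-hydroxy-2-[3-hydroxy-3-(2,4,6-trimethoxyphenyl)propanoyl]-5-methoxy-6-(3-methylbut-2-enyl)phenyl trifluoromethanesulfonate | COc1cc(OC)c(C(O)CC(=O)c2c(O)cc(OC)c(CC=C(C)C)c2OS(=O)(=O)C(F)(F)F)c(OC)c1
F5 | step 5 | (1R)-3-[2-hydroxy-4-methoxy-5-(3-methylbut-2-enyl)-6-(trifluoromethylsulfonyloxy)phenyl]-3-oxo-1-(2,4,6-trimethoxyphenyl)propyl 2-methylpropanoate | COc1cc(OC)c([C@@H](CC(=O)c2c(O)cc(OC)c(CC=C(C)C)c2OS(=O)(=O)C(F)(F)F)OC(=O)C(C)C)c(OC)c1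
F6 | step 3 | 1-[2,6-dihydroxy-4-methoxy-3-(3-methylbut-2-enyl)phenyl]ethanone | CC(=O)c1c(O)cc(OC)c(CC=C(C)C)c1O
F7 | step 3 | 1-[6-(tert-butyldimethylsilyloxy)-2-hydroxy-4-methoxy-3-(3-methylbut-2-enyl)phenyl]ethanone | CC(=O)c1c(O[Si](C)(C)C(C)(C)C)cc(OC)c(CC=C(C)C)c1O
F8 | step 3 | 2-acetyl-3-(tert-butyldimethylsilyloxy)-5-methoxy-6-(3-methylbut-2-enyl)phenyl trifluoromethanesulfonate | CC(=O)c1c(O[Si](C)(C)C(C)(C)C)cc(OC)c(CC=C(C)C)c1OS(=O)(=O)C(F)(F)F
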